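Retrosynthetic overview
- Last bond: the C6–CH2–C3' bridge, made by adding 6-ethyl-4-hydroxy-5-methyl-2-pyrone to an ortho-quinone methide that fluoride releases from a bis-silylated C6 benzylic acetate.
- Before that: the C3=C4 bond by quinone dehydrogenation of the chroman, and the C8 acyl group with its (S) centre by aryllithium addition to the Weinreb amide of (S)-2-methylbutanoic acid.
- Central disconnection: the benzene ring (bonds C8–C8a, C5–C6, C7–C8, C4a–C5) from a dihydropyranyl diazoketone and a siloxyalkyne by photo-Wolff benzannulation.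
- Feature the strategy rests on: O1–C8a=C4a of the chromene is the enol ether of 2,2-dimethyl-3,4-dihydro-2H-pyran. The benzene ring can therefore be grown on the preformed pyran ring, with O1 next to the open C8 and the three ring oxygens all different (O1 ether, C5 free OH, C7 silyl ether).
- Ring order: dihydropyran ring (hetero-Diels–Alder), then benzene ring (benzannulation); the pyrone ring is made separately and joined last.

Key step: step 5

Remark on the chemistry: the compounds marked as starting materials in the list are taken as commercial. A benzylic silyl ether on this trioxygenated ring would itself be attacked by a quinone oxidant, so the C6 CH2OTBS group is exchanged for an acetate before the dehydrogenation. That acetate then serves as the leaving group in the final coupling.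

Step 1
Reactants: 1 acrolein; 2 2-methylpropene
Product: 3 2,2-dimethyl-3,4-dihydro-2H-pyran
Conditions: excess 2, hydroquinone (cat.), neat, sealed autoclave, ca. 200 °C; distillation
Reagents that add atoms: none
Why: A thermal inverse-electron-demand hetero-Diels–Alder reaction between the enal as heterodiene and the alkene should bond oxygen to the more substituted alkene carbon, so the gem-dimethyl group lands next to the ring oxygen, while excess alkene and the inhibitor hold back dimerisation and polymerisation of acrolein.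

Step 2
Reactants: 3 2,2-dimethyl-3,4-dihydro-2H-pyran; 4 N-methoxy-N-methylacetamide
Product: 6 1-(6,6-dimethyl-5,6-dihydro-4H-pyran-2-yl)ethan-1-one, via vinyllithium 5 (not isolated)
Conditions: t-BuLi, THF (1 equiv), pentane, −78 to 0 °C; then 4, −78 °C to rt; aq. NH4Cl
Reagents that add atoms: none
Why: tert-Butyllithium removes the vinylic proton next to the ring oxygen (α-alkoxyvinyl lithiation) and vinyllithium 5 is acylated only once by the N-methoxy-N-methylamide (Weinreb ketone synthesis).

Step 3
Reactants: 6 1-(6,6-dimethyl-5,6-dihydro-4H-pyran-2-yl)ethan-1-one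
Product: 8 2-diazo-1-(6,6-dimethyl-5,6-dihydro-4H-pyran-2-yl)ethan-1-one, via trifluoroacetyl diketone 7 (not isolated)
Conditions: LiN(SiMe3)2, THF, −78 °C; CF3CO2CH2CF3; aq. HCl; then MsN3, Et3N, H2O, MeCN, rt
Reagents that add atoms: methanesulfonyl azide, CS(=O)(=O)N=[N+]=[N-]
Why: Kinetic deprotonation at the methyl group and Claisen-type trifluoroacetylation activate the ketone as 1,3-diketone 7, which undergoes diazo transfer with loss of the trifluoroacetyl group (detrifluoroacetylative Regitz diazo transfer), a sequence mild enough for the base-sensitive enone.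

Step 4
Reactants: 9 tert-butyldimethyl(prop-2-yn-1-yloxy)silane
Product: 12 3-(tert-butyldimethylsilyloxy)-1-(triisopropylsilyloxy)prop-1-yne, via lithium acetylide 10 (not isolated), via lithium ynolate 11 (not isolated)
Conditions: n-BuLi, THF, −78 °C; LiOOt-Bu (from t-BuOOH and LiN(SiMe3)2), THF, −78 to 0 °C; TIPSOTf, −78 to 0 °C
Reagents that add atoms: tert-butyl hydroperoxide, CC(C)(C)OO; triisopropylsilyl trifluoromethanesulfonate, CC(C)[Si](OS(=O)(=O)C(F)(F)F)(C(C)C)C(C)C
Why: Lithium acetylide 10 is oxidised at carbon by the electrophilic oxygen of lithium tert-butyl peroxide to ynolate 11 (acetylide oxidation), which the bulky silyl triflate traps on oxygen to give an isolable TIPS ynol ether.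

Step 5
Reactants: 8 2-diazo-1-(6,6-dimethyl-5,6-dihydro-4H-pyran-2-yl)ethan-1-one; 12 3-(tert-butyldimethylsilyloxy)-1-(triisopropylsilyloxy)prop-1-yne
Product: 17 6-(tert-butyldimethylsilyloxymethyl)-2,2-dimethyl-7-(triisopropylsilyloxy)chroman-5-ol, via vinylketene 13 (not isolated), via vinylcyclobutenone 14 (not isolated), via dienylketene 15 (not isolated), via cyclohexadienone 16 (not isolated)
Conditions: hν (254 nm, quartz), degassed ClCH2CH2Cl, rt; then 80 °C
Reagents that add atoms: none
Why: Light expels N2 from 8 and the dihydropyranyl carbon migrates (Wolff rearrangement, forming C8–C8a) to give vinylketene 13, whose carbonyl carbon becomes C5 and whose α-carbon becomes C8; siloxyalkyne 12 adds by [2+2] (C5–C6 and C7–C8) to give vinylcyclobutenone 14, which opens by 4π electrocyclisation to dienylketene 15. The benzene ring is then closed by a thermal disrotatory 6π electrocyclisation (C4a–C5) to cyclohexadienone 16, which tautomerises to phenol 17; warming to 80 °C after irradiation should drive any remaining 14 through this sequence. The closest known reaction type is the photo-Wolff (Danheiser) benzannulation of unsaturated and (hetero)aryl diazomethyl ketones with siloxyalkynes, which gives resorcinol monosilyl ethers; the α-alkoxyvinyl ketone used here is a new member of that substrate class. No stereocentre is formed. The step needs a single orientation in the [2+2] event, and this is secured by the match between the electrophilic ketene carbonyl carbon and the nucleophilic alkyne carbon β to the siloxy group, the one that carries CH2OTBS. Because the enol-ether oxygen, the ketene-derived hydroxyl and the alkyne-derived silyl ether end on C8a, C5 and C7, the product has three different oxygens and one open aromatic position, C8.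

Step 6
Reactants: 17 6-(tert-butyldimethylsilyloxymethyl)-2,2-dimethyl-7-(triisopropylsilyloxy)chroman-5-ol
Product: 18 6-(tert-butyldimethylsilyloxymethyl)-2,2-dimethyl-5,7-bis(triisopropylsilyloxy)chromane
Conditions: TIPSOTf, 2,6-lutidine, CH2Cl2, 0 °C to rt
Reagents that add atoms: triisopropylsilyl trifluoromethanesulfonate, CC(C)[Si](OS(=O)(=O)C(F)(F)F)(C(C)C)C(C)C
Why: O-Silylation of the remaining phenol with a reactive silyl triflate and a hindered base masks the acidic proton before the organolithium step and matches the C7 group, so both come off together at the end.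

Step 7
Reactants: 18 6-(tert-butyldimethylsilyloxymethyl)-2,2-dimethyl-5,7-bis(triisopropylsilyloxy)chromane
Product: 19 8-bromo-6-(tert-butyldimethylsilyloxymethyl)-2,2-dimethyl-5,7-bis(triisopropylsilyloxy)chromane
Conditions: NBS, MeCN, 0 °C, dark
Reagents that add atoms: N-bromosuccinimide, O=C1CCC(=O)N1Br
Why: Electrophilic aromatic bromination can only take place at C8, the single unsubstituted ring carbon, which is activated by two ortho oxygens and one para oxygen.

Step 8
Reactants: 20 (S)-2-methylbutanoic acid
Product: 22 (S)-N-methoxy-N,2-dimethylbutanamide, via acylimidazole 21 (not isolated)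
Conditions: CDI, CH2Cl2, 0 °C to rt; then MeNHOMe·HCl, rt
Reagents that add atoms: N,O-dimethylhydroxylamine hydrochloride, CNOC.Cl
Why: Activation of the acid as acylimidazole 21 and aminolysis (CDI amide coupling) proceed under near-neutral conditions in which the α-stereocentre of this simple alkyl acid should keep its (S) configuration.

Step 9
Reactants: 19 8-bromo-6-(tert-butyldimethylsilyloxymethyl)-2,2-dimethyl-5,7-bis(triisopropylsilyloxy)chromane; 22 (S)-N-methoxy-N,2-dimethylbutanamide
Product: 24 (S)-1-[6-(tert-butyldimethylsilyloxymethyl)-2,2-dimethyl-5,7-bis(triisopropylsilyloxy)chroman-8-yl]-2-methylbutan-1-one, via aryllithium 23 (not isolated)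
Conditions: t-BuLi (2 equiv), THF, −78 °C; then 22, −78 to −20 °C; aq. NH4Cl at −20 °C
Reagents that add atoms: none
Why: Bromine–lithium exchange at −78 °C, faster than silyl migration from the neighbouring oxygen, gives aryllithium 23, and its single addition to the N-methoxy-N-methylamide (Weinreb ketone synthesis) releases the ketone only on cold quench, so the (S) centre from 20 should be carried over unchanged.

Step 10
Reactants: 24 (S)-1-[6-(tert-butyldimethylsilyloxymethyl)-2,2-dimethyl-5,7-bis(triisopropylsilyloxy)chroman-8-yl]-2-methylbutan-1-one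
Product: 25 {2,2-dimethyl-8-[(S)-2-methylbutanoyl]-5,7-bis(triisopropylsilyloxy)chroman-6-yl}methyl acetate
Conditions: Ac2O, Cu(OTf)2 (cat.), CH2Cl2, 0 °C
Reagents that add atoms: acetic anhydride, CC(=O)OC(C)=O
Why: Lewis-acid-catalysed acetolysis of a silyl ether converts the primary benzylic TBS ether into the acetate (ionisation of the activated benzylic C–O bond would lead to the same acetate), while the hindered aryl TIPS ethers and the ketone should be left alone.

Step 11
Reactants: 25 {2,2-dimethyl-8-[(S)-2-methylbutanoyl]-5,7-bis(triisopropylsilyloxy)chroman-6-yl}methyl acetate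
Product: 26 {2,2-dimethyl-8-[(S)-2-methylbutanoyl]-5,7-bis(triisopropylsilyloxy)-2H-chromen-6-yl}methyl acetate
Conditions: DDQ, 1,4-dioxane, 100 °C
Reagents that add atoms: none
Why: Quinone dehydrogenation of a 2,2-dimethylchroman proceeds by hydride abstraction at C4 (cation stabilised by the oxygens on C5, C7 and C8a) and loss of a C3 proton, whereas the C6 methylene is disarmed by its acetoxy group and by the two flanking OTIPS groups that twist its C–H bonds out of alignment with the ring.

Step 12
Reactants: 27 pentan-3-one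
Product: 28 (Z)-3-(trimethylsilyloxy)pent-2-ene
Conditions: TMSOTf, Et3N, Et2O, 0 °C to rt
Reagents that add atoms: trimethylsilyl trifluoromethanesulfonate, C[Si](C)(C)OS(=O)(=O)C(F)(F)F
Why: Soft enolisation of the symmetrical ketone (silyl enol ether formation) raises no regiochemical question, and the alkene geometry is of no consequence for the next step.

Step 13
Reactants: 28 (Z)-3-(trimethylsilyloxy)pent-2-ene; 29 malonyl dichloride
Product: 31 6-ethyl-4-hydroxy-5-methyl-2H-pyran-2-one, via keto acid chloride 30 (not isolated)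
Conditions: Et2O, −78 °C to rt
Reagents that add atoms: none
Why: C-Acylation of the silyl enol ether by one acid chloride group gives keto acid chloride 30, whose enolised ethyl ketone oxygen closes the lactone on the second acid chloride (malonyl dichloride pyrone annulation of a silyl enol ether), placing ethyl on C6 and methyl on C5.

Step 14
Reactants: 26 {2,2-dimethyl-8-[(S)-2-methylbutanoyl]-5,7-bis(triisopropylsilyloxy)-2H-chromen-6-yl}methyl acetate; 31 6-ethyl-4-hydroxy-5-methyl-2H-pyran-2-one
Product: 33 3-({5,7-dihydroxy-2,2-dimethyl-8-[(S)-2-methylbutanoyl]-2H-chromen-6-yl}methyl)-6-ethyl-4-hydroxy-5-methyl-2H-pyran-2-one (CNP0212387.1), via quinone methide 32 (not isolated)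
Conditions: 31 (excess), Bu4NF, THF, 0 °C to rt; dilute aq. HCl
Reagents that add atoms: none
Why: Fluoride cleaves the aryl TIPS ethers and acetate is expelled from the ortho benzylic position to give quinone methide 32, to which the soft C3 of the 4-hydroxy-2-pyrone adds in a Michael reaction that restores the aromatic ring, while the acidic pyrone in excess buffers the medium so the α-stereocentre should not epimerise.

Compound list
1 | acrolein | C=CC=O | starting material
2 | 2-methylpropene | CC(C)=C | starting material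
3 | 2,2-dimethyl-3,4-dihydro-2H-pyran | CC1(C)CCC=CO1 | intermediate
4 | N-methoxy-N-methylacetamide | CON(C)C(C)=O | starting material
5 | 6-lithio-2,2-dimethyl-3,4-dihydro-2H-pyran (vinyllithium) | [Li]C1=CCCC(C)(C)O1 | intermediate
6 | 1-(6,6-dimethyl-5,6-dihydro-4H-pyran-2-yl)ethan-1-one | CC(=O)C1=CCCC(C)(C)O1 | intermediate
7 | 1-(6,6-dimethyl-5,6-dihydro-4H-pyran-2-yl)-4,4,4-trifluorobutane-1,3-dione (trifluoroacetyl diketone) | O=C(CC(=O)C(F)(F)F)C1=CCCC(C)(C)O1 | intermediate
8 | 2-diazo-1-(6,6-dimethyl-5,6-dihydro-4H-pyran-2-yl)ethan-1-one | CC1(C)CCC=C(O1)C(=O)C=[N+]=[N-] | intermediate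
9 | tert-butyldimethyl(prop-2-yn-1-yloxy)silane | C#CCO[Si](C)(C)C(C)(C)C | starting material
10 | lithium 3-(tert-butyldimethylsilyloxy)prop-1-yn-1-ide (lithium acetylide) | [Li]C#CCO[Si](C)(C)C(C)(C)C | intermediate
11 | lithium 3-(tert-butyldimethylsilyloxy)prop-1-yn-1-olate (lithium ynolate) | [Li]OC#CCO[Si](C)(C)C(C)(C)C | intermediate
12 | 3-(tert-butyldimethylsilyloxy)-1-(triisopropylsilyloxy)prop-1-yne | CC(C)[Si](OC#CCO[Si](C)(C)C(C)(C)C)(C(C)C)C(C)C | intermediate
13 | 2-(6,6-dimethyl-5,6-dihydro-4H-pyran-2-yl)ethen-1-one (vinylketene) | O=C=CC1=CCCC(C)(C)O1 | intermediate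
14 | 2-(tert-butyldimethylsilyloxymethyl)-4-(6,6-dimethyl-5,6-dihydro-4H-pyran-2-yl)-3-(triisopropylsilyloxy)cyclobut-2-en-1-one (racemic vinylcyclobutenone) | O=C1C(CO[Si](C)(C)C(C)(C)C)=C(O[Si](C(C)C)(C(C)C)C(C)C)C1C2=CCCC(C)(C)O2 | intermediate
15 | 2-(tert-butyldimethylsilyloxymethyl)-4-(6,6-dimethyl-5,6-dihydro-4H-pyran-2-yl)-3-(triisopropylsilyloxy)buta-1,3-dien-1-one, ketene and dihydropyranyl groups cis on C3=C4 (dienylketene) | O=C=C(CO[Si](C)(C)C(C)(C)C)/C(O[Si](C(C)C)(C(C)C)C(C)C)=C\C1=CCCC(C)(C)O1 | intermediate
16 | 6-(tert-butyldimethylsilyloxymethyl)-2,2-dimethyl-7-(triisopropylsilyloxy)-2,3,4,4a-tetrahydro-5H-chromen-5-one (racemic cyclohexadienone) | O=C1C(CO[Si](C)(C)C(C)(C)C)=C(O[Si](C(C)C)(C(C)C)C(C)C)C=C2OC(C)(C)CCC12 | intermediate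
17 | 6-(tert-butyldimethylsilyloxymethyl)-2,2-dimethyl-7-(triisopropylsilyloxy)chroman-5-ol | CC1(C)CCc2c(O)c(CO[Si](C)(C)C(C)(C)C)c(O[Si](C(C)C)(C(C)C)C(C)C)cc2O1 | intermediate
18 | 6-(tert-butyldimethylsilyloxymethyl)-2,2-dimethyl-5,7-bis(triisopropylsilyloxy)chromane | CC1(C)CCc2c(O[Si](C(C)C)(C(C)C)C(C)C)c(CO[Si](C)(C)C(C)(C)C)c(O[Si](C(C)C)(C(C)C)C(C)C)cc2O1 | intermediate
19 | 8-bromo-6-(tert-butyldimethylsilyloxymethyl)-2,2-dimethyl-5,7-bis(triisopropylsilyloxy)chromane | CC1(C)CCc2c(O[Si](C(C)C)(C(C)C)C(C)C)c(CO[Si](C)(C)C(C)(C)C)c(O[Si](C(C)C)(C(C)C)C(C)C)c(Br)c2O1 | intermediate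
20 | (S)-2-methylbutanoic acid | OC(=O)[C@@H](C)CC | starting material
21 | (S)-1-(1H-imidazol-1-yl)-2-methylbutan-1-one (acylimidazole) | O=C(n1ccnc1)[C@@H](C)CC | intermediate
22 | (S)-N-methoxy-N,2-dimethylbutanamide | CON(C)C(=O)[C@@H](C)CC | intermediate
23 | 8-lithio-6-(tert-butyldimethylsilyloxymethyl)-2,2-dimethyl-5,7-bis(triisopropylsilyloxy)chromane (aryllithium) | CC1(C)CCc2c(O[Si](C(C)C)(C(C)C)C(C)C)c(CO[Si](C)(C)C(C)(C)C)c(O[Si](C(C)C)(C(C)C)C(C)C)c([Li])c2O1 | intermediate
24 | (S)-1-[6-(tert-butyldimethylsilyloxymethyl)-2,2-dimethyl-5,7-bis(triisopropylsilyloxy)chroman-8-yl]-2-methylbutan-1-one | CC1(C)CCc2c(O[Si](C(C)C)(C(C)C)C(C)C)c(CO[Si](C)(C)C(C)(C)C)c(O[Si](C(C)C)(C(C)C)C(C)C)c(C(=O)[C@@H](C)CC)c2O1 | intermediate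
25 | {2,2-dimethyl-8-[(S)-2-methylbutanoyl]-5,7-bis(triisopropylsilyloxy)chroman-6-yl}methyl acetate | CC1(C)CCc2c(O[Si](C(C)C)(C(C)C)C(C)C)c(COC(C)=O)c(O[Si](C(C)C)(C(C)C)C(C)C)c(C(=O)[C@@H](C)CC)c2O1 | intermediate
26 | {2,2-dimethyl-8-[(S)-2-methylbutanoyl]-5,7-bis(triisopropylsilyloxy)-2H-chromen-6-yl}methyl acetate | CC1(C)C=Cc2c(O[Si](C(C)C)(C(C)C)C(C)C)c(COC(C)=O)c(O[Si](C(C)C)(C(C)C)C(C)C)c(C(=O)[C@@H](C)CC)c2O1 | intermediate
27 | pentan-3-one | CCC(=O)CC | starting material
28 | (Z)-3-(trimethylsilyloxy)pent-2-ene | C/C=C(/CC)O[Si](C)(C)C | intermediate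
29 | malonyl dichloride | ClC(=O)CC(Cl)=O | starting material
30 | 4-methyl-3,5-dioxoheptanoyl chloride (racemic keto acid chloride) | CCC(=O)C(C)C(=O)CC(Cl)=O | intermediate
31 | 6-ethyl-4-hydroxy-5-methyl-2H-pyran-2-one | CCc1oc(=O)cc(O)c1C | intermediate
32 | (S)-2,2-dimethyl-6-methylidene-8-(2-methylbutanoyl)-5-(triisopropylsilyloxy)-2H-chromen-7(6H)-one (ortho-quinone methide) | C=C1C(=O)C(C(=O)[C@@H](C)CC)=C2OC(C)(C)C=CC2=C1O[Si](C(C)C)(C(C)C)C(C)C | intermediate
33 | 3-({5,7-dihydroxy-2,2-dimethyl-8-[(S)-2-methylbutanoyl]-2H-chromen-6-yl}methyl)-6-ethyl-4-hydroxy-5-methyl-2H-pyran-2-one (CNP0212387.1) | CCc1oc(=O)c(Cc2c(O)c3c(c(C(=O)[C@@H](C)CC)c2O)OC(C)(C)C=C3)c(O)c1C | target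

Total step count: 14. Longest linear sequence: 10 steps (1, 2, 3, 5, 6, 7, 9, 10, 11, 14).

Steps most likely to fail

Step 5 (benzannulation). Secondary photochemistry or dimerisation of the electron-rich vinylketene may outrun its capture by the alkyne, or the sequence may stall at the cyclobutenone stage. The fallback sets out from acid 20 and pyrone 31 and comes back to the route at target 33; it takes the benzene ring from phloroglucinol instead of building it. Acid 20 with (COCl)2 and catalytic DMF should give (S)-2-methylbutanoyl chloride F1. Friedel–Crafts acylation of phloroglucinol with F1 (AlCl3, PhNO2–CH2Cl2, rt) should give (S)-2-methyl-1-(2,4,6-trihydroxyphenyl)butan-1-one F2. Condensation of F2 with 3-methylbut-2-enal (ethylenediammonium diacetate, toluene, heat), followed by oxa-6π closure, should give (S)-1-(5,7-dihydroxy-2,2-dimethyl-2H-chromen-8-yl)-2-methylbutan-1-one F3, which has to be separated from its 6-acyl regioisomer. Pyrone 31 with dimethylmethylideneammonium iodide (MeCN, rt) should give the Mannich base 3-[(dimethylamino)methyl]-6-ethyl-4-hydroxy-5-methyl-2H-pyran-2-one F4. Warming F4 with F3 should expel dimethylamine and alkylate the free C6 position of F3 to give 33. This path is shorter, but it gives up the regiocontrol of the main route and exposes the stereocentre to AlCl3.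

Step 11 (dehydrogenation). Hydride abstraction may occur at the C6 benzylic methylene instead of C4, or the acyl-deactivated, fully silylated ring may react so slowly that the benzylic acetate ionises on long heating. The fallback sets out from 25 and comes back at 26; it replaces hydride abstraction by a radical C–H bromination and an elimination. NBS with catalytic AIBN (PhCF3, 80 °C) should brominate the less hindered secondary benzylic C4 position to give {4-bromo-2,2-dimethyl-8-[(S)-2-methylbutanoyl]-5,7-bis(triisopropylsilyloxy)chroman-6-yl}methyl acetate F5 as a mixture of C4 epimers. E2 elimination of HBr with DBU (THF, rt) should then give 26.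

Step 9 (acylation). Addition of the hindered aryllithium to the α-branched amide may be slow, which leaves time for oxygen-to-carbon silyl migration or for proton abstraction from the amide. The fallback sets out from 19 and comes back at 24; it uses a more reactive electrophile and then adjusts the oxidation level. The aryllithium from 19 (t-BuLi, THF, −78 °C) is quenched at −78 °C with (S)-2-methylbutanal, freshly made from (S)-2-methylbutan-1-ol. This should give (2S)-1-[6-(tert-butyldimethylsilyloxymethyl)-2,2-dimethyl-5,7-bis(triisopropylsilyloxy)chroman-8-yl]-2-methylbutan-1-ol F6 as a mixture of epimers at the carbinol carbon. Dess–Martin oxidation (NaHCO3, CH2Cl2, rt) removes that centre and should give 24.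

Further compounds
F1 | step 5 | (S)-2-methylbutanoyl chloride | ClC(=O)[C@@H](C)CC
F2 | step 5 | (S)-2-methyl-1-(2,4,6-trihydroxyphenyl)butan-1-one | O=C(c1c(O)cc(O)cc1O)[C@@H](C)CC
F3 | step 5 | (S)-1-(5,7-dihydroxy-2,2-dimethyl-2H-chromen-8-yl)-2-methylbutan-1-one | CC1(C)C=Cc2c(O)cc(O)c(C(=O)[C@@H](C)CC)c2O1
F4 | step 5 | 3-[(dimethylamino)methyl]-6-ethyl-4-hydroxy-5-methyl-2H-pyran-2-one | CCc1oc(=O)c(CN(C)C)c(O)c1C
F5 | step 11 | {4-bromo-2,2-dimethyl-8-[(S)-2-methylbutanoyl]-5,7-bis(triisopropylsilyloxy)chroman-6-yl}methyl acetate | CC1(C)CC(Br)c2c(O[Si](C(C)C)(C(C)C)C(C)C)c(COC(C)=O)c(O[Si](C(C)C)(C(C)C)C(C)C)c(C(=O)[C@@H](C)CC)c2O1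
F6 | step 9 | (2S)-1-[6-(tert-butyldimethylsilyloxymethyl)-2,2-dimethyl-5,7-bis(triisopropylsilyloxy)chroman-8-yl]-2-methylbutan-1-ol | CC1(C)CCc2c(O[Si](C(C)C)(C(C)C)C(C)C)c(CO[Si](C)(C)C(C)(C)C)c(O[Si](C(C)C)(C(C)C)C(C)C)c(C(O)[C@@H](C)CC)c2O1
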